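**Plan**

1. Numbering follows the heptadecatrienoic acid name (C1 = CO2H, C5 = stereocentre, C1' = first carbon of the furylpropylidene group). The retrosynthesis cuts the C2=C1' alkene, the C2–C3 bond, and at C5 both the C5–C6 bond to the farnesyl CH2 and the C5–isopropenyl bond.
2. C5 is an acyclic CH carbon bonded to three carbon groups (the isopropenyl carbon, the farnesyl CH2 C6 and the C4–C3 ethylene arm). It can therefore begin as an oxygen-bound, lithiated CH carbon that takes the first group from boron by a 1,2-shift and the second by a boron-to-alkene olefination. The only ring, the furan, is bought; no ring is formed.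
3. Forward: nerol → 1,5-enyne → E-iodoalkene → (2E,6Z)-farnesyl boronic ester; propane-1,3-diol → silyl-protected triisopropylbenzoate; union of these two with isopropenyllithium at C5; then alcohol, iodide, phosphonate, olefination with 3-(furan-3-yl)propanal, saponification.
4. Stereochemistry: C5 from (−)-sparteine-directed deprotonation followed by stereospecific shifts; 7E from syn-carboalumination; 11Z carried over from nerol; 2Z from the trifluoroethyl phosphonate olefination.

Key step: step 8

Remark 1: a 2,4,6-triisopropylbenzoate (TIB ester) is chosen over a dialkylcarbamate as leaving group on the carbenoid carbon, because its boronate complex should rearrange on gentle warming without MgBr2, which would turn isopropenyllithium into a Grignard reagent in the same flask.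
Remark 2: salts that are only the deprotonated form of a numbered compound (alkoxides, phosphonate enolates, the lithium carboxylate before acidification) and short-lived mechanistic species such as oxaphosphetanes are treated as forms of the parent compound and carry no number.

**Route**

Step 1
Reactants: 1 nerol
Product: 2 neryl bromide
Conditions: PBr3 (0.4 equiv), Et2O, −10 °C; used at once
Reagents that add atoms: phosphorus tribromide, BrP(Br)Br
Why: Bromination of a primary allylic alcohol with PBr3 (substitution through the phosphite ester) at low temperature should keep the Z alkene and avoid allylic transposition.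

Step 2
Reactants: 2 neryl bromide
Product: 4 (5Z)-6,10-dimethylundeca-5,9-dien-1-yne, via silylated enyne 3 (not isolated)
Conditions: 1-(trimethylsilyl)propyne, n-BuLi, THF, −78 to −20 °C; 2, −78 °C to rt; then MeOH, K2CO3 (cat.), rt
Reagents that add atoms: 1-(trimethylsilyl)prop-1-yne, CC#C[Si](C)(C)C
Why: The propargylic lithium reagent alkylates the primary allylic bromide by SN2 at CH2Br (propargylation, the silyl group blocking the alkyne terminus), and base-catalysed methanolysis then cleaves the C–Si bond (protodesilylation).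

Step 3
Reactants: 4 (5Z)-6,10-dimethylundeca-5,9-dien-1-yne
Product: 6 (1E,5Z)-1-iodo-2,6,10-trimethylundeca-1,5,9-triene, via alkenyldimethylalane 5 (not isolated)
Conditions: Me3Al, Cp2ZrCl2 (0.25 equiv), CH2Cl2, 0 °C to rt; then I2, THF, −30 to 0 °C
Reagents that add atoms: trimethylaluminium, C[Al](C)C; iodine, II
Why: Zirconium-catalysed methylalumination of the terminal alkyne (Negishi carboalumination) adds CH3 and Al syn with Al at the terminus, and iodinolysis with retention gives the E iodoalkene that becomes C7=C8, while the trisubstituted alkenes stay untouched.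

Step 4
Reactants: 6 (1E,5Z)-1-iodo-2,6,10-trimethylundeca-1,5,9-triene
Product: 9 (2E,6Z)-farnesyl pinacol boronate, via alkenyllithium 7 (not isolated), via chloromethyl boronate complex 8 (not isolated)
Conditions: t-BuLi (2.0 equiv), Et2O, −78 °C; ClCH2Bpin, −78 °C to rt
Reagents that add atoms: 2-(chloromethyl)-4,4,5,5-tetramethyl-1,3,2-dioxaborolane, ClCB1OC(C)(C)C(C)(C)O1
Why: Iodine–lithium exchange with retention gives the alkenyllithium, which adds to boron, and 1,2-shift of the alkenyl group with loss of chloride (Matteson homologation) should give the allylic boronic ester without touching the alkene geometry.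

Step 5
Reactants: 10 propane-1,3-diol
Product: 11 3-[(tert-butyldimethylsilyl)oxy]propan-1-ol
Conditions: NaH (1.0 equiv), THF, rt; then TBSCl (1.0 equiv), rt
Reagents that add atoms: tert-butyldimethylsilyl chloride, CC(C)(C)[Si](C)(C)Cl
Why: O-Silylation of the sparingly soluble monosodium alkoxide of a symmetrical diol should favour the mono ether.

Step 6
Reactants: 11 3-[(tert-butyldimethylsilyl)oxy]propan-1-ol
Product: 12 3-[(tert-butyldimethylsilyl)oxy]propyl 2,4,6-triisopropylbenzoate
Conditions: 2,4,6-triisopropylbenzoic acid, PPh3, DIAD, THF, 0 °C to rt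
Reagents that add atoms: 2,4,6-triisopropylbenzoic acid, CC(C)c1cc(C(C)C)c(C(=O)O)c(C(C)C)c1
Why: Mitsunobu esterification of a primary alcohol is the usual way to attach the hindered benzoate that later directs alpha-lithiation, and the silyl ether is inert to it.

Step 7
Reactants: 13 2-bromopropene
Product: 14 isopropenyllithium
Conditions: t-BuLi (2.0 equiv), Et2O, −78 °C; kept cold and used as a solution
Reagents that add atoms: tert-butyllithium, [Li]C(C)(C)C
Why: Bromine–lithium exchange, the second equivalent of t-BuLi destroying the t-BuBr formed, should give a clean solution of the alkenyllithium.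

Step 8
Reactants: 12 3-[(tert-butyldimethylsilyl)oxy]propyl 2,4,6-triisopropylbenzoate; 9 (2E,6Z)-farnesyl pinacol boronate; 14 isopropenyllithium
Product: 20 tert-butyl(dimethyl){[(3S,5E,9Z)-6,10,14-trimethyl-3-(prop-1-en-2-yl)pentadeca-5,9,13-trien-1-yl]oxy}silane, via lithiated benzoate 15 (not isolated), via first boronate complex 16 (not isolated), via secondary boronic ester 17 (not isolated), via alkenyl boronate complex 18 (not isolated), via iodoalkyl boronic ester 19 (not isolated)
Conditions: 12 (1.3 equiv), (−)-sparteine, s-BuLi, Et2O, −78 °C, 5 h; 9 (1.0 equiv), −78 °C, 1 h, then 35 °C; THF, 14 (1.5 equiv), −78 °C; I2 (1.5 equiv), MeOH, −78 °C; NaOMe, MeOH, −78 °C to rt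
Reagents that add atoms: none
Why: s-BuLi/(−)-sparteine removes the pro-S hydrogen next to the benzoate oxygen of 12, and the configurationally stable carbanion 15 bonds to the boron of 9 with retention (16); on warming, the farnesyl CH2 moves from boron to carbon anti to the leaving benzoate, with inversion, which forms the C5–C6 bond (17). Isopropenyllithium 14 then gives boronate 18, I2 forms an iodonium ion on its isopropenyl group, the secondary alkyl group shifts from boron to carbon with retention (19), and NaOMe induces anti elimination of boron and iodide, which forms the C5–isopropenyl bond (20). The closest known reaction types are the lithiation–borylation of sparteine-lithiated primary alkyl benzoates and carbamates with pinacol boronic esters and the Zweifel olefination of secondary boronic esters; no ring is closed. The one new stereocentre is controlled by the chiral diamine in the deprotonation, and retention, inversion and retention in the three later events carry it through to the configuration that is 5R in the target (3S in 20 by the priority rules). The step needs I2 to react at the boron-bound alkene and not at the trisubstituted chain alkenes or the new 1,1-disubstituted one, which the high nucleophilicity of the alkenyl boronate at −78 °C and the limited charge of I2 should secure; the farnesyl geometry is safe because the allyl group migrates through its boron-bound CH2 without any allyl cation or π-allyl metal species.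

Step 9
Reactants: 20 tert-butyl(dimethyl){[(3S,5E,9Z)-6,10,14-trimethyl-3-(prop-1-en-2-yl)pentadeca-5,9,13-trien-1-yl]oxy}silane
Product: 21 (3S,5E,9Z)-6,10,14-trimethyl-3-(prop-1-en-2-yl)pentadeca-5,9,13-trien-1-ol
Conditions: Bu4NF, THF, 0 °C to rt
Reagents that add atoms: none
Why: Fluoride-mediated desilylation should free the primary alcohol without affecting the alkenes or the stereocentre.

Step 10
Reactants: 21 (3S,5E,9Z)-6,10,14-trimethyl-3-(prop-1-en-2-yl)pentadeca-5,9,13-trien-1-ol
Product: 22 (3S,5E,9Z)-1-iodo-6,10,14-trimethyl-3-(prop-1-en-2-yl)pentadeca-5,9,13-triene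
Conditions: I2, PPh3, imidazole, CH2Cl2, 0 °C
Reagents that add atoms: iodine, II
Why: Appel-type iodination proceeds by SN2 displacement of the oxyphosphonium group under near-neutral conditions that should spare the four alkenes.

Step 11
Reactants: 22 (3S,5E,9Z)-1-iodo-6,10,14-trimethyl-3-(prop-1-en-2-yl)pentadeca-5,9,13-triene; 23 methyl 2-[bis(2,2,2-trifluoroethoxy)phosphoryl]acetate
Product: 24 methyl (5R,7E,11Z)-2-[bis(2,2,2-trifluoroethoxy)phosphoryl]-8,12,16-trimethyl-5-(prop-1-en-2-yl)heptadeca-7,11,15-trienoate
Conditions: 23 (3 equiv), NaH, DMSO, rt; then 22, rt to 40 °C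
Reagents that add atoms: none
Why: SN2 C-alkylation of the phosphonoacetate enolate by an unhindered primary iodide, with the enolate in excess to suppress dialkylation; the new phosphonate-bearing carbon forms as both epimers, which does not matter because it becomes sp2 in step 14.

Step 12
Reactants: 25 furan-3-carbaldehyde
Product: 26 (2E)-3-(furan-3-yl)prop-2-enal
Conditions: Ph3P=CHCHO (1.05 equiv), toluene, 80 °C
Reagents that add atoms: (triphenylphosphoranylidene)acetaldehyde, O=CC=P(c1ccccc1)(c1ccccc1)c1ccccc1
Why: Wittig reaction of an aromatic aldehyde with the stabilised formylmethylene ylide should give the E enal, and holding the ylide near one equivalent limits a second homologation.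

Step 13
Reactants: 26 (2E)-3-(furan-3-yl)prop-2-enal
Product: 27 3-(furan-3-yl)propanal
Conditions: diethyl 2,6-dimethyl-1,4-dihydropyridine-3,5-dicarboxylate (Hantzsch ester), dibenzylammonium trifluoroacetate (5 mol %), THF, rt
Reagents that add atoms: none
Why: Iminium-catalysed transfer hydrogenation from the Hantzsch ester (organocatalytic conjugate reduction) should reduce only the conjugated C=C bond and leave the aldehyde and the furan ring alone.

Step 14
Reactants: 24 methyl (5R,7E,11Z)-2-[bis(2,2,2-trifluoroethoxy)phosphoryl]-8,12,16-trimethyl-5-(prop-1-en-2-yl)heptadeca-7,11,15-trienoate; 27 3-(furan-3-yl)propanal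
Product: 28 methyl (2Z,5R,7E,11Z)-2-[3-(furan-3-yl)propylidene]-8,12,16-trimethyl-5-(prop-1-en-2-yl)heptadeca-7,11,15-trienoate
Conditions: KN(SiMe3)2, 18-crown-6, THF, −78 °C; then 27 (1.5 equiv), −78 °C
Reagents that add atoms: none
Why: Still–Gennari olefination, in which the electron-poor phosphonate with a crown-separated potassium counter-ion eliminates faster than the adduct can equilibrate, should place the ester cis to the aldehyde-derived chain (2Z), any minor E isomer being removed by chromatography.

Step 15
Reactants: 28 methyl (2Z,5R,7E,11Z)-2-[3-(furan-3-yl)propylidene]-8,12,16-trimethyl-5-(prop-1-en-2-yl)heptadeca-7,11,15-trienoate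
Product: 29 (2Z,5R,7E,11Z)-2-[3-(furan-3-yl)propylidene]-8,12,16-trimethyl-5-(prop-1-en-2-yl)heptadeca-7,11,15-trienoic acid
Conditions: LiOH·H2O, THF/MeOH/H2O, 40 °C; then dilute HCl to pH 4, 0 °C
Reagents that add atoms: lithium hydroxide, [Li+].[OH-]
Why: Saponification of the methyl ester followed by mild acidification should give the acid without moving the trisubstituted alkene, opening the furan or touching the remote stereocentre.

**Compound list**

1 | nerol, (2Z)-3,7-dimethylocta-2,6-dien-1-ol | CC(C)=CCC/C(C)=C\CO | starting material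
2 | neryl bromide, (2Z)-1-bromo-3,7-dimethylocta-2,6-diene | CC(C)=CCC/C(C)=C\CBr | intermediate
3 | [(5Z)-6,10-dimethylundeca-5,9-dien-1-yn-1-yl]trimethylsilane (not isolated) | C[Si](C)(C)C#CCC/C=C(/C)CCC=C(C)C | intermediate
4 | (5Z)-6,10-dimethylundeca-5,9-dien-1-yne | C#CCC/C=C(/C)CCC=C(C)C | intermediate
5 | dimethyl[(1E,5Z)-2,6,10-trimethylundeca-1,5,9-trien-1-yl]alumane (not isolated) | C[Al](C)/C=C(\C)CC/C=C(/C)CCC=C(C)C | intermediate
6 | (1E,5Z)-1-iodo-2,6,10-trimethylundeca-1,5,9-triene | I/C=C(\C)CC/C=C(/C)CCC=C(C)C | intermediate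
7 | [(1E,5Z)-2,6,10-trimethylundeca-1,5,9-trien-1-yl]lithium (not isolated) | [Li]/C=C(\C)CC/C=C(/C)CCC=C(C)C | intermediate
8 | lithium (chloromethyl)(pinacolato)[(1E,5Z)-2,6,10-trimethylundeca-1,5,9-trien-1-yl]borate (not isolated) | [Li+].ClC[B-]1(/C=C(\C)CC/C=C(/C)CCC=C(C)C)OC(C)(C)C(C)(C)O1 | intermediate
9 | (2E,6Z)-farnesyl pinacol boronate, 4,4,5,5-tetramethyl-2-[(2E,6Z)-3,7,11-trimethyldodeca-2,6,10-trien-1-yl]-1,3,2-dioxaborolane | CC1(C)OB(C/C=C(\C)CC/C=C(/C)CCC=C(C)C)OC1(C)C | intermediate
10 | propane-1,3-diol | OCCCO | starting material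
11 | 3-[(tert-butyldimethylsilyl)oxy]propan-1-ol | CC(C)(C)[Si](C)(C)OCCCO | intermediate
12 | 3-[(tert-butyldimethylsilyl)oxy]propyl 2,4,6-triisopropylbenzoate | CC(C)c1cc(C(C)C)c(C(=O)OCCCO[Si](C)(C)C(C)(C)C)c(C(C)C)c1 | intermediate
13 | 2-bromopropene | C=C(C)Br | starting material
14 | isopropenyllithium (prop-1-en-2-yllithium), used as a solution | [Li]C(C)=C | intermediate
15 | (S)-3-[(tert-butyldimethylsilyl)oxy]-1-lithiopropyl 2,4,6-triisopropylbenzoate, present as its (−)-sparteine complex (not isolated) | [Li][C@H](OC(=O)c1c(C(C)C)cc(C(C)C)cc1C(C)C)CCO[Si](C)(C)C(C)(C)C | intermediate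
16 | lithium (pinacolato)[(2E,6Z)-farnesyl]{(1S)-3-[(tert-butyldimethylsilyl)oxy]-1-[(2,4,6-triisopropylbenzoyl)oxy]propyl}borate (not isolated) | [Li+].CC1(C)O[B-](C/C=C(\C)CC/C=C(/C)CCC=C(C)C)([C@H](OC(=O)c2c(C(C)C)cc(C(C)C)cc2C(C)C)CCO[Si](C)(C)C(C)(C)C)OC1(C)C | intermediate
17 | 2-[(3S,5E,9Z)-1-[(tert-butyldimethylsilyl)oxy]-6,10,14-trimethylpentadeca-5,9,13-trien-3-yl]-4,4,5,5-tetramethyl-1,3,2-dioxaborolane (not isolated) | CC1(C)OB([C@@H](C/C=C(\C)CC/C=C(/C)CCC=C(C)C)CCO[Si](C)(C)C(C)(C)C)OC1(C)C | intermediate
18 | lithium (pinacolato)(prop-1-en-2-yl)[(3S,5E,9Z)-1-[(tert-butyldimethylsilyl)oxy]-6,10,14-trimethylpentadeca-5,9,13-trien-3-yl]borate (not isolated) | [Li+].C=C(C)[B-]1([C@@H](C/C=C(\C)CC/C=C(/C)CCC=C(C)C)CCO[Si](C)(C)C(C)(C)C)OC(C)(C)C(C)(C)O1 | intermediate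
19 | 2-[(3S,5E,9Z)-3-{2-[(tert-butyldimethylsilyl)oxy]ethyl}-1-iodo-2,6,10,14-tetramethylpentadeca-5,9,13-trien-2-yl]-4,4,5,5-tetramethyl-1,3,2-dioxaborolane, both C2 epimers (not isolated) | CC1(C)OB(C(C)(CI)[C@@H](C/C=C(\C)CC/C=C(/C)CCC=C(C)C)CCO[Si](C)(C)C(C)(C)C)OC1(C)C | intermediate
20 | tert-butyl(dimethyl){[(3S,5E,9Z)-6,10,14-trimethyl-3-(prop-1-en-2-yl)pentadeca-5,9,13-trien-1-yl]oxy}silane | C=C(C)[C@@H](C/C=C(\C)CC/C=C(/C)CCC=C(C)C)CCO[Si](C)(C)C(C)(C)C | intermediate
21 | (3S,5E,9Z)-6,10,14-trimethyl-3-(prop-1-en-2-yl)pentadeca-5,9,13-trien-1-ol | C=C(C)[C@@H](C/C=C(\C)CC/C=C(/C)CCC=C(C)C)CCO | intermediate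
22 | (3S,5E,9Z)-1-iodo-6,10,14-trimethyl-3-(prop-1-en-2-yl)pentadeca-5,9,13-triene | C=C(C)[C@@H](C/C=C(\C)CC/C=C(/C)CCC=C(C)C)CCI | intermediate
23 | methyl 2-[bis(2,2,2-trifluoroethoxy)phosphoryl]acetate | COC(=O)CP(=O)(OCC(F)(F)F)OCC(F)(F)F | starting material
24 | methyl (5R,7E,11Z)-2-[bis(2,2,2-trifluoroethoxy)phosphoryl]-8,12,16-trimethyl-5-(prop-1-en-2-yl)heptadeca-7,11,15-trienoate, both C2 epimers | C=C(C)[C@@H](C/C=C(\C)CC/C=C(/C)CCC=C(C)C)CCC(C(=O)OC)P(=O)(OCC(F)(F)F)OCC(F)(F)F | intermediate
25 | furan-3-carbaldehyde | O=Cc1ccoc1 | starting material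
26 | (2E)-3-(furan-3-yl)prop-2-enal | O=C/C=C/c1ccoc1 | intermediate
27 | 3-(furan-3-yl)propanal | O=CCCc1ccoc1 | intermediate
28 | methyl (2Z,5R,7E,11Z)-2-[3-(furan-3-yl)propylidene]-8,12,16-trimethyl-5-(prop-1-en-2-yl)heptadeca-7,11,15-trienoate | C=C(C)[C@@H](C/C=C(\C)CC/C=C(/C)CCC=C(C)C)CC/C(=C/CCc1ccoc1)C(=O)OC | intermediate
29 | (2Z,5R,7E,11Z)-2-[3-(furan-3-yl)propylidene]-8,12,16-trimethyl-5-(prop-1-en-2-yl)heptadeca-7,11,15-trienoic acid, CNP0235819.1 | C=C(C)[C@@H](C/C=C(\C)CC/C=C(/C)CCC=C(C)C)CC/C(=C/CCc1ccoc1)C(=O)O | target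

**Step count and risks**

Total: 15 steps. Longest linear sequence: 10 steps (steps 1, 2, 3, 4, 8, 9, 10, 11, 14, 15).

Steps most likely to fail:

1. Step 8 (key step). With the diamine, lithium benzoate and surplus organolithium all in one flask, iodine may be diverted to the amine or to the chain alkenes and the second boronate complex may form incompletely. Any warming of the lithiated benzoate before capture would also erode enantiomeric purity. The fallback sets out from 12 and comes back at 20. Compound 12 is lithiated as in step 8 and quenched with Me3SnCl to give (S)-3-[(tert-butyldimethylsilyl)oxy]-1-(trimethylstannyl)propyl 2,4,6-triisopropylbenzoate F1, which can be purified and checked for enantiomeric purity. Tin–lithium exchange (n-BuLi, Et2O, −78 °C) regenerates 15 without diamine, 9 is added and the mixture warmed, and boronic ester 17 is then isolated by chromatography. Pure 17 is olefinated in a separate operation with 14, I2 and NaOMe in THF/MeOH to give 20.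

2. Step 11. The trifluoroethyl phosphonate enolate is weakly nucleophilic and base-sensitive, so the SN2 reaction may be slow, with dialkylation and loss of trifluoroethoxide competing. The fallback sets out from 22 and 27 and comes back at 28, replacing steps 11 and 14 by a cross-coupling. Aldehyde 27 is condensed with methyl 2-[bis(2,2,2-trifluoroethoxy)phosphoryl]-2-bromoacetate (KN(SiMe3)2, 18-crown-6, THF, −78 °C) to give methyl (2E)-2-bromo-5-(furan-3-yl)pent-2-enoate F2, in which the ester is cis to the furylethyl chain. Zinc insertion into 22 (Zn dust, LiCl, THF, 40 °C) gives [(3S,5E,9Z)-6,10,14-trimethyl-3-(prop-1-en-2-yl)pentadeca-5,9,13-trien-1-yl]zinc iodide F3. Negishi coupling of F3 with F2 (Pd(PPh3)4, THF, rt) then forms the C2–C3 bond with retention of alkene geometry and gives 28.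

3. Step 4. The alkenyllithium may add twice to boron, the 1,2-shift of the boronate complex may be incomplete, and the allylic boronic ester may be lost by protodeboronation during isolation. The fallback sets out from 6 and comes back at 9. Alkenyllithium 7, generated as in step 4, is quenched with paraformaldehyde to give (2E,6Z)-farnesol F4. Corey–Kim chlorination (N-chlorosuccinimide, Me2S, CH2Cl2, −30 to 0 °C) gives (2E,6Z)-farnesyl chloride F5 without allylic transposition. Borylation of F5 with B2pin2 under Pd2(dba)3 catalysis (THF, 60 °C) then gives 9; the alkene geometry would have to be checked at this point because an allylpalladium intermediate is involved.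

**Further compounds**

F1 | step 8 | (S)-3-[(tert-butyldimethylsilyl)oxy]-1-(trimethylstannyl)propyl 2,4,6-triisopropylbenzoate | C[Sn](C)(C)[C@H](OC(=O)c1c(C(C)C)cc(C(C)C)cc1C(C)C)CCO[Si](C)(C)C(C)(C)C
F2 | step 11 | methyl (2E)-2-bromo-5-(furan-3-yl)pent-2-enoate | COC(=O)/C(Br)=C\CCc1ccoc1
F3 | step 11 | [(3S,5E,9Z)-6,10,14-trimethyl-3-(prop-1-en-2-yl)pentadeca-5,9,13-trien-1-yl]zinc iodide | C=C(C)[C@@H](C/C=C(\C)CC/C=C(/C)CCC=C(C)C)CC[Zn]I
F4 | step 4 | (2E,6Z)-farnesol, (2E,6Z)-3,7,11-trimethyldodeca-2,6,10-trien-1-ol | OC/C=C(\C)CC/C=C(/C)CCC=C(C)C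
F5 | step 4 | (2E,6Z)-farnesyl chloride, (2E,6Z)-1-chloro-3,7,11-trimethyldodeca-2,6,10-triene | ClC/C=C(\C)CC/C=C(/C)CCC=C(C)C
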